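## Retrosynthetic overview
1. The CO2H is unmasked last from a methyl ester. The (E,E)-dienyl comes from an HWE reaction on a neopentyl aldehyde (from CH2OTBS). The C1 ethyl alkene comes from a ketone via enol triflate and Fe-catalysed ethyl coupling.
2. Ring 2 (the cyclohexene, C4=C5) is formed second, by RCM of an isopropenyl/vinyl diene.
3. The vicinal quaternary centres C6–C7 come from a Z-allylic ester Ireland–Claisen, built on a ketal-protected cyclopentane acid.
4. Ring 1 (the cyclopentane with C3, C3a, C7a) is formed first. It comes from cuprate conjugate addition and enolate alkylation on (R)-4-methylcyclopentenone, which is trans,trans-selective.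
5. The enone comes from meso cis-3,5-diacetoxycyclopentene by enzymatic desymmetrization. The side-chain alcohol comes from citraconic anhydride.

Assumption: the absolute configuration is taken exactly from the given SMILES. Enone 5 and enol ether 6 are used crude and immediately.

## Route

**Step 1**
Reactants: 1, cis-3,5-diacetoxycyclopent-1-ene (meso)
Product: 2, (1R,4S)-4-hydroxycyclopent-2-en-1-yl acetate
Conditions: electric-eel acetylcholinesterase (hydrolase, EC 3.1.1.7), 0.1 M phosphate buffer pH 7.0, 25 °C, pH-stat with NaOH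
Reagents that add atoms: water, O
Why: hydrolase-catalysed, enantiotopic-group-selective monohydrolysis (asymmetric desymmetrization) sets the first stereocentre.

**Step 2**
Reactants: 2
Product: 3, (R)-4-acetoxycyclopent-2-en-1-one
Conditions: DMP, NaHCO3, CH2Cl2, 0 → 25 °C
Reagents that add atoms: none
Why: Dess–Martin oxidation of the free allylic alcohol leaves the acetate-bearing stereocentre untouched.

**Step 3**
Reactants: 3
Product: 4, (3R,4R)-4-acetoxy-3-methylcyclopentan-1-one (Me trans to OAc)
Conditions: Me2CuLi (1.5 equiv), Et2O, –78 °C; sat. NH4Cl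
Reagents that add atoms: lithium dimethylcuprate, [Li+].C[Cu-]C
Why: cuprate 1,4-addition occurs anti to the γ-acetoxy group, setting the methyl stereocentre (future C3).

**Step 4**
Reactants: 4
Product: 5, (R)-4-methylcyclopent-2-en-1-one
Conditions: DBU, CH2Cl2, 0 °C, 10 min; filter through silica and use at once
Reagents that add atoms: none
Why: E1cB loss of AcOH through the C5 enolate (β-acetoxy ketone elimination) removes the OAc stereocentre and leaves the methyl stereocentre untouched.

**Step 5**
Reactants: 5
Product: 6, TMS enol ether of trans-3-isopropenyl-4-methylcyclopentanone (enol double bond toward the isopropenyl-bearing carbon)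
Conditions: H2C=C(Me)MgBr (2 equiv), CuBr·SMe2 (1 equiv), THF, –78 °C; then TMSCl, HMPA, –78 → 25 °C
Reagents that add atoms: isopropenylmagnesium bromide, C=C(C)[Mg]Br; chlorotrimethylsilane, C[Si](C)(C)Cl
Why: conjugate addition of the alkenylcuprate anti to the 4-methyl group sets C3a, and the regiodefined enolate is trapped as the silyl enol ether (Noyori-type three-component logic).

**Step 6**
Reactants: 6
Product: 7, methyl 2-[4-methyl-2-oxo-5-(prop-1-en-2-yl)cyclopentyl]acetate (CH2CO2Me trans to isopropenyl, isopropenyl trans to Me)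
Conditions: MeLi (1.05 equiv), THF, –78 → 0 °C; then HMPA, BrCH2CO2Me, –78 → –20 °C
Reagents that add atoms: methyl bromoacetate, COC(=O)CBr
Why: MeLi regenerates the regiodefined lithium enolate, and SN2 alkylation occurs anti to the adjacent isopropenyl group, setting C7a.

**Step 7**
Reactants: 7
Product: 8, methyl 2-[8-methyl-7-(prop-1-en-2-yl)-1,4-dioxaspiro[4.4]nonan-6-yl]acetate
Conditions: (Me3SiOCH2)2 (1.5 equiv), TMSOTf (5 mol %), CH2Cl2, –78 → 0 °C
Reagents that add atoms: 1,2-bis(trimethylsilyloxy)ethane, C[Si](C)(C)OCCO[Si](C)(C)C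
Why: Noyori ketalization under non-acidic conditions masks the ketone, since it is more acidic than the ester and must survive LDA.

**Step 8**
Reactants: 8
Product: 9, methyl 2-[8-methyl-7-(prop-1-en-2-yl)-1,4-dioxaspiro[4.4]nonan-6-yl]propanoate (C7 epimer mixture)
Conditions: LDA (1.2 equiv), THF, –78 °C; then MeI (3 equiv), DMPU, –78 → 0 °C
Reagents that add atoms: iodomethane, CI
Why: ester-enolate C-methylation; the new CH(Me) centre is destroyed again on enolization in step 13, so its configuration is irrelevant.

**Step 9**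
Reactants: 9
Product: 10, the corresponding propanoic acid
Conditions: LiOH·H2O (5 equiv), THF/MeOH/H2O 3:1:1, 50 °C; then 1 M HCl to pH 3
Reagents that add atoms: water (hydroxide), O
Why: saponification of an unhindered secondary-alkyl methyl ester; no stereocentre is affected.

**Step 10**
Reactants: 11, citraconic anhydride
Product: 12, (Z)-2-methylbut-2-ene-1,4-diol
Conditions: LiAlH4 (2.5 equiv), THF, 0 → 25 °C
Reagents that add atoms: none
Why: hydride reduction of the anhydride keeps the ring-enforced cis alkene, so the two CH2OH groups are cis (Z).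

**Step 11**
Reactants: 12
Product: 13, (2Z)-4-[(tert-butyldimethylsilyl)oxy]-3-methylbut-2-en-1-ol
Conditions: TBSCl (1.0 equiv), imidazole, CH2Cl2, 0 °C; chromatographic separation of regioisomers
Reagents that add atoms: tert-butyldimethylsilyl chloride, CC(C)(C)[Si](C)(C)Cl
Why: chemoselective mono-silylation of a primary allylic diol; the isomer silylated on the methyl-bearing side is isolated, and the Z geometry is unchanged.

**Step 12**
Reactants: 10; 13
Product: 14, (2Z)-4-(TBSO)-3-methylbut-2-en-1-yl 2-[8-methyl-7-(prop-1-en-2-yl)-1,4-dioxaspiro[4.4]nonan-6-yl]propanoate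
Conditions: EDC·HCl (1.5 equiv), DMAP (0.2 equiv), CH2Cl2, 0 → 25 °C
Reagents that add atoms: none
Why: Steglich esterification with the primary allylic alcohol; no stereocentre is created.

**Step 13**
Reactants: 14
Product: 15, 4-(TBSO)-2,3-dimethyl-2-[8-methyl-7-(prop-1-en-2-yl)-1,4-dioxaspiro[4.4]nonan-6-yl]-3-vinylbutanoic acid (C6/C7 configured as in the target)
Conditions: LDA (1.5 equiv), THF, –78 °C; TBSCl (3 equiv), –78 → 25 °C, then 60 °C, 12 h; K2CO3, MeOH/H2O
Reagents that add atoms: none (the silyl ester is cleaved on work-up)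
Why: In the Ireland–Claisen [3,3], LDA/THF puts the bulky C7a group cis to the allyl oxygen. With the Z-allylic alkene this goes through a chair transition state that fixes the C6/C7 relative configuration as in the target. The bulky C1 ketal shields one face of the ketene acetal, which directs the allyl terminus to the correct face relative to C7a.

**Step 14**
Reactants: 15
Product: 16, methyl ester of 15
Conditions: TMSCHN2 (3 equiv), MeOH/PhMe, 0 → 25 °C
Reagents that add atoms: trimethylsilyldiazomethane, C[Si](C)(C)C=[N+]=[N-] (adds CH3)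
Why: diazoalkane methylation works on a very hindered acid without touching the stereocentres.

**Step 15**
Reactants: 16
Product: 17, trans-fused hexahydroindene ketal with C4=C5 (C4-Me, C6-Me/CH2OTBS, C7-Me/CO2Me)
Conditions: Grubbs II (10 mol %), toluene (5 mM), 80 °C, 12 h
Reagents that add atoms: none (ethylene is lost)
Why: ring-closing metathesis of the isopropenyl and vinyl groups forms the trisubstituted cyclohexene; the trans ring fusion is already fixed by C3a/C7a.

**Step 16**
Reactants: 17
Product: 18, the C1 ketone (hydrindenone)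
Conditions: PPTS (0.3 equiv), acetone/H2O 10:1, 60 °C
Reagents that add atoms: water, O
Why: acid-catalysed dioxolane hydrolysis; the neopentyl TBS ether and the alkene survive.

**Step 17**
Reactants: 18
Product: 19, Δ1,2 enol triflate
Conditions: KHMDS (1.2 equiv), THF, –78 °C; PhNTf2 (1.3 equiv), –78 → 0 °C
Reagents that add atoms: N-phenyl-bis(trifluoromethanesulfonimide), O=S(=O)(C(F)(F)F)N(c1ccccc1)S(=O)(=O)C(F)(F)F
Why: kinetic enolization occurs at C2 because C7a is flanked by the quaternary C7, giving the regiodefined C1=C2 enol triflate.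

**Step 18**
Reactants: 19
Product: 20, C1-ethyl cyclopentene (TBS ether, methyl ester)
Conditions: EtMgBr (2 equiv), Fe(acac)3 (5 mol %), THF/NMP, 0 °C, 20 min
Reagents that add atoms: ethylmagnesium bromide, CC[Mg]Br
Why: iron-catalysed Kumada coupling of the enol triflate retains the alkene position, and the hindered ester is untouched at 0 °C.

**Step 19**
Reactants: 20
Product: 21, primary alcohol (CH2OH on C6)
Conditions: TBAF (3 equiv), THF, 50 °C
Reagents that add atoms: none
Why: fluoride desilylation of the neopentyl TBS ether.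

**Step 20**
Reactants: 21
Product: 22, C6 aldehyde
Conditions: DMP (1.5 equiv), NaHCO3, CH2Cl2, 25 °C
Reagents that add atoms: none
Why: oxidation gives a quaternary-α aldehyde with no α-H, so it cannot epimerize.

**Step 21**
Reactants: 22; 23, diethyl (E)-cinnamylphosphonate
Product: 24, methyl ester of the target (E,E-dienyl)
Conditions: 23 (2 equiv), NaH (2 equiv), THF, 0 → 60 °C; add 22
Reagents that add atoms: none beyond reactant 23
Why: Horner–Wadsworth–Emmons olefination of the stabilized allylic phosphonate gives the (E,E)-diene, retaining the cinnamyl alkene geometry.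

**Step 22**
Reactants: 24
Product: 25, 22-nor-zyggomphic acid B
Conditions: TMSOK (4 equiv), THF, 60 °C, 12 h; 1 M HCl
Reagents that add atoms: none
Why: the silanolate attacks the methyl carbon (SN2 dealkylation), avoiding the very hindered acyl carbon and leaving all alkenes and stereocentres unchanged.

## Compound list
1 | cis-3,5-diacetoxycyclopent-1-ene | CC(=O)O[C@H]1C=C[C@@H](OC(C)=O)C1 | starting material
2 | (1R,4S)-4-hydroxycyclopent-2-en-1-yl acetate | CC(=O)O[C@H]1C=C[C@@H](O)C1 | intermediate
3 | (R)-4-acetoxycyclopent-2-en-1-one | CC(=O)O[C@H]1C=CC(=O)C1 | intermediate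
4 | (3R,4R)-4-acetoxy-3-methylcyclopentan-1-one | CC(=O)O[C@@H]1CC(=O)C[C@H]1C | intermediate
5 | (R)-4-methylcyclopent-2-en-1-one | C[C@@H]1CC(=O)C=C1 | intermediate
6 | TMS enol ether of trans-3-isopropenyl-4-methylcyclopentanone | C=C(C)[C@H]1[C@H](C)CC(O[Si](C)(C)C)=C1 | intermediate
7 | methyl 2-[4-methyl-2-oxo-5-(prop-1-en-2-yl)cyclopentyl]acetate | C=C(C)[C@H]1[C@H](C)CC(=O)[C@@H]1CC(=O)OC | intermediate
8 | methyl 2-[8-methyl-7-(prop-1-en-2-yl)-1,4-dioxaspiro[4.4]nonan-6-yl]acetate | C=C(C)[C@H]1[C@H](C)CC2(OCCO2)[C@@H]1CC(=O)OC | intermediate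
9 | corresponding methyl propanoate (C7 epimers) | C=C(C)[C@H]1[C@H](C)CC2(OCCO2)[C@@H]1C(C)C(=O)OC | intermediate
10 | corresponding propanoic acid | C=C(C)[C@H]1[C@H](C)CC2(OCCO2)[C@@H]1C(C)C(=O)O | intermediate
11 | citraconic anhydride | CC1=CC(=O)OC1=O | starting material
12 | (Z)-2-methylbut-2-ene-1,4-diol | OC/C=C(/C)CO | intermediate
13 | (2Z)-4-(TBSO)-3-methylbut-2-en-1-ol | OC/C=C(/C)CO[Si](C)(C)C(C)(C)C | intermediate
14 | Z-allylic ester of 10 with 13 | C=C(C)[C@H]1[C@H](C)CC2(OCCO2)[C@@H]1C(C)C(=O)OC/C=C(/C)CO[Si](C)(C)C(C)(C)C | intermediate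
15 | Claisen acid | C=C(C)[C@H]1[C@H](C)CC2(OCCO2)[C@@H]1[C@@](C)(C(=O)O)[C@](C)(C=C)CO[Si](C)(C)C(C)(C)C | intermediate
16 | methyl ester of 15 | C=C(C)[C@H]1[C@H](C)CC2(OCCO2)[C@@H]1[C@@](C)(C(=O)OC)[C@](C)(C=C)CO[Si](C)(C)C(C)(C)C | intermediate
17 | RCM product (cyclohexene ketal) | O1CCOC12C[C@@H](C)[C@@H]3C(C)=C[C@](C)(CO[Si](C)(C)C(C)(C)C)[C@](C)(C(=O)OC)[C@H]32 | intermediate
18 | C1 ketone | O=C1C[C@@H](C)[C@@H]2C(C)=C[C@](C)(CO[Si](C)(C)C(C)(C)C)[C@](C)(C(=O)OC)[C@@H]12 | intermediate
19 | enol triflate | FC(F)(F)S(=O)(=O)OC1=C[C@@H](C)[C@@H]2C(C)=C[C@](C)(CO[Si](C)(C)C(C)(C)C)[C@](C)(C(=O)OC)[C@@H]12 | intermediate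
20 | C1-ethyl alkene (TBS ether, methyl ester) | CCC1=C[C@@H](C)[C@@H]2C(C)=C[C@](C)(CO[Si](C)(C)C(C)(C)C)[C@](C)(C(=O)OC)[C@@H]12 | intermediate
21 | primary alcohol | CCC1=C[C@@H](C)[C@@H]2C(C)=C[C@](C)(CO)[C@](C)(C(=O)OC)[C@@H]12 | intermediate
22 | aldehyde | CCC1=C[C@@H](C)[C@@H]2C(C)=C[C@](C)(C=O)[C@](C)(C(=O)OC)[C@@H]12 | intermediate
23 | diethyl (E)-cinnamylphosphonate | CCOP(=O)(OCC)C/C=C/c1ccccc1 | starting material
24 | methyl ester of the target | CCC1=C[C@@H](C)[C@@H]2C(C)=C[C@](C)(/C=C/C=C/c3ccccc3)[C@](C)(C(=O)OC)[C@@H]12 | intermediate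
25 | 22-nor-zyggomphic acid B | CCC1=C[C@@H](C)[C@@H]2C(C)=C[C@](C)(/C=C/C=C/c3ccccc3)[C@](C)(C(=O)O)[C@@H]12 | target

## Totals
Total steps: 22. Longest linear sequence: 20 steps (steps 1–9 and 12–22; steps 10–11 form the side-chain branch).

## Three steps most likely to fail
1. **Step 13 (Ireland–Claisen).** Forming vicinal quaternary centres is slow, and the facial selectivity relative to C7a depends on the ketal out-competing the C3a side.
   Fallback: drop the Claisen/RCM pair and build a trans-fused Hagemann-type enone instead. This uses a Robinson-type annulation on the cyclopentanone that carries CH2CO2Me at C7a and an acetyl at C3a (from ozonolysis of the isopropenyl). Then add a dienyl nucleophile conjugately to the β-methyl enone for C6, and methylate the C7 ester enolate axially. Both steps are ring-controlled.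
2. **Step 15 (RCM).** Closing a trans-fused trisubstituted cyclohexene next to two quaternary centres may stall.
   Fallback: ozonolyse the isopropenyl and vinyl groups of 16 to a methyl ketone and an aldehyde, then close C4=C5 by intramolecular McMurry coupling.
3. **Step 21 (HWE on the neopentyl aldehyde).** The reaction may be slow or give poor E,E selectivity.
   Fallback: Takai olefination (CrCl2, CHI3) to the (E)-vinyl iodide, then Suzuki coupling with (E)-styrylboronic acid.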